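In this vessel reagent appears as gas dissolves, up to a saturation of 63 mM. Three substrates take it, while starting material also attacks target to give side product.

all flasks: gas 63 mM (held)

| run | starting material | second substrate | third substrate | remark | time |
|---|---|---|---|---|---|
| noon | 0.10 M | 0.10 M | 0.020 M | run made earlier |  |
| autumn | 0.10 M | 0.10 M | 0.013 M | run made earlier |  |
| dusk | 0.10 M | 0.10 M | 0.030 M | run made earlier |  |
| zeta | 0.10 M | 0.100 M | 0.0200 M | everything together at the start | 2.5 h |
| theta | 0.10 M (fed, over 1.0 h) | 0.100 M | 0.0200 M | all else is in the flask from the start; the feed brings no volume worth counting | 2.5 h |
| eta | 0.10 M | 0.100 M (in portions, 5, over 1.0 h) | 0.0200 M | first portion at the start, last at 1.0 h | 2.5 h |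
| alpha | 0.10 M | 0.100 M (fed, over 1.0 h) | 0.0200 M | all else is in the flask from the start; the feed brings no volume worth counting | 2.5 h |

noon run (percent of the starting material charged): time / min: target / % = 5.00: 39.8; 15.0: 65.8; 25.0: 65.0; 40.0: 65.4; 50.0: 64.9; 80.0: 66.8; 90.0: 65.6

autumn run (percent of the starting material charged): time / h: target / % = 0.250: 67.4; 0.333: 66.6; 0.500: 67.1; 0.833: 67.2; 1.33: 67.9; 2.00: 66.4; 3.00: 67.3

dusk run (percent of the starting material charged): time / h: target / % = 0.167: 61.0; 0.500: 64.7; 0.833: 65.0; 1.33: 65.9; 2.00: 64.9; 2.50: 65.5; 3.00: 63.7

(readings scatter by 1 percentage point)

- a species is counted by the starting material in it: one side product counts as two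
- at the start none of reagent is dissolved
- reactions considered so far: starting material + reagent -> target; second substrate + reagent -> second product; third substrate + reagent -> third product; gas <-> reagent; starting material + target -> side product

1. the best flask by amount of target, in percent of the starting material charged; "all alike" if 1.5 percentage points covers them all (zeta / theta / eta / alpha / all alike)
2. amount of target at the end, in percent of the starting material charged, zeta
3. amount of target at the end, in percent of the starting material charged, theta
4. amount of target at the end, in percent of the starting material charged, eta
5. amount of target at the end, in percent of the starting material charged, alpha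

Freeze two things: reagent at a steady level, and target at half its final amount. Each portion of starting material then takes the main path or the side path, and the side path costs one target as well. With u as side rate over main rate, the yield Y is (one − u)/(one + u), and u is σY/two. Reading this back from the noon plateau of 65.6% gives 0.634 for σ, the side number: side rate constant times charge of starting material, over main rate constant times reagent level.

The rule does not ask how starting material enters. So one extreme of theta, with reagent at the noon level, simply repeats the plateau, and I expect zeta there too. The other extreme, σ near zero, turns the charge into target. Theta lies between them, and its reagent level places it. Noon drew reagent at about 0.742 M h⁻¹ if the substrates finished by 15.0 min, while the theta feed asks 0.100 M h⁻¹. Because that is the smaller draw, I take the shortfall below saturation to shrink in proportion. Assuming noon stood at 0.5 of saturation, reagent rises 1.87-fold, σ becomes 0.340, and theta gives 76.9%. Eta and alpha still hold the starting material in full from the start, so I place them just above the plateau, below theta.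

The forecast, higher than my figure for theta, names theta best with zeta 65.6%, theta 85% (74% to 94%), eta 67% and alpha 68%, saying “Selectivity should improve strongly”.

The flasks give zeta 66.1%, theta 82.3%, eta 69.8% and alpha 70.3%, so theta is best. At the end of its feed, theta held 0.0600 M reagent.

    starting material + reagent → target (k = 9.88 M⁻¹ min⁻¹)
    second substrate + reagent → second product (k = 5.15 M⁻¹ min⁻¹)
    third substrate + reagent → third product (k = 22.4 M⁻¹ min⁻¹)
    gas ⇌ reagent, rate k4*(csat - [reagent]) (kL = 0.475 min⁻¹)
    starting material + target → side product (k = 1.32 M⁻¹ min⁻¹)

Put back into the rule, theta's yield gives σ = 0.236, smaller than noon's by a factor of 2.69. For the neighbour of theta charged with 0.40 M and fed over the same 1.0 h, I reckon a feed of 0.400 M h⁻¹ against the gas constant of 0.475 min⁻¹ to hold reagent near 0.0490 M, lower than the 0.0600 M in theta at the end of its feed. σ then moves with the charge and with that lower reagent level to 1.16, which gives 53.0%. The computed flask gives 52.6%.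

The runs stem from a simulated flask with made-up constants.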